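Time counts in these runs as a product with D. Dusk at 30.0 h, autumn at 20.0 h and midnight at 15.0 h all reach D charge times time = 3.00 M·h, and their readings of Q + E lie close together, with mean 5.13%, though the charges differ.

| flask | J | D | remark | time |
|---|---|---|---|---|
| dusk | 0.20 M | 0.10 M | run made earlier |  |
| autumn | 0.20 M | 0.15 M | run made earlier |  |
| midnight | 0.30 M | 0.20 M | run made earlier |  |
| flask | 0.20 M | 0.200 M |  | 25 h |

- dusk (time / h: Q / %, E / %): 2.50: 0.5, 0; 4.00: 0, 0.3; 6.00: 0, 0.4; 10.0: 0.7, 0.5; 20.0: 1.0, 0; 30.0: 3.7, 1.5
- autumn (time / h: Q / %, E / %): 5.00: 0.6, 0; 10.0: 2.5, 0; 15.0: 2.4, 1.5; 20.0: 4.4, 1.3; 25.0: 5.6, 1.8; 30.0: 5.3, 1.8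
- midnight (time / h: Q / %, E / %): 2.50: 0, 0; 5.00: 0.4, 0.3; 8.00: 1.3, 0.7; 15.0: 3.2, 1.3; 30.0: 6.4, 2.0

(scatter of a reading: 0.5 percentage points)

- a reading or a percentage of E counts all its forms, free or not

* equivalents of D to J, everything else as given, that leave most Q at 25 h
* the amount of Q then, in percent of the J charged
* the amount of Q with the amounts as given

Take each addition as pseudo-first-order at a given D, and let the exposure θ be the time integral of D. Q + E lies two additions from J, through an unseen mono adduct. With one constant k for both, Q + E is about half the square of kθ at low conversion, and the mean reading gives k = 0.107 L mol⁻¹ h⁻¹. The J lost is one minus exp(−kθ). D used per J is that loss plus Q + E, and D is taken to fall in a straight line.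

Two extreme versions of this flask can be solved in the head. With D held at its charge, θ = 5.00 M·h; with D falling to zero, θ = 2.50 M·h. Put through the balance, the first returns 3.61 M·h, less than it assumed, and the second returns 4.33 M·h, more than it assumed. The reckoning therefore puts this flask between them. One more round from the midpoint gives the exposure of this flask, 3.91 M·h. Scaling the readings of Q by the square of θ gives Q about 6.41% at the charges given.

The forecast says 5.5% for those charges, and 9.5% at 4 equiv: “Allowing for D consumption and the lag, that is about 4 equiv”. Its 5.5% is lower than the reckoning here.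

The simulation gives 7.03% at the charges given, and most Q, 15.6%, at 3.10 equiv.

    J + D → Z + G (k = 0.00150 L mol⁻¹ min⁻¹)
    D + Z → Q + G (k = 0.00360 L mol⁻¹ min⁻¹)
    D + Q → E + G (k = 0.00450 L mol⁻¹ min⁻¹)
    D + E ⇌ X, settled at all times (K = 2.40 L mol⁻¹)

Z is the mono adduct and G a by-product. The reckoned θ implies D at 56.4% of its charge after 25.0 h, and the flask holds 56.9%. The consumption of D is only a part of what holds Q down: the same flask with D kept at its charge gives 9.47% of Q instead of 7.03%. The time allowed has a larger effect than this: the same flask read at 250 h holds 14.3% of Q.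

The same flask read at 6.0 h is reckoned at θ = 1.12 M·h, so Q + E should be 0.719%. The computed flask holds Q 1.01% and E 0.109%, so the reckoning falls short by 0.4 percentage points.

(The readings are simulated for an exercise; the scatter is artificial.)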